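**Retrosynthetic overview**

1. The last events are cleavage of all thirteen alkyl ethers and, before that, an Ullmann ether coupling between the C1 hydroxyl of a ring D–E phenol and C4 of an iodinated ring C that already carries rings B and A.
2. The strategy rests on ring D: five contiguous oxygen-bearing carbons (C1 with O–ring C, C6 with O–ring E, C5, C4 and C3 with hydroxyls) and one C–H (C2). C1, C6, C5 and C4 with their oxygens map onto the four carbons of squaric acid, and C3–C2 onto the two carbons of an enol ether.
3. Ring D is the only ring that is built: a 4-(1-ethoxyvinyl)-4-methoxycyclobutenone that already holds the ring E aryloxy group on the future C6 is ring-expanded thermally (Moore rearrangement), which forms the C1–C2 bond.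
4. The ring D–ring E ether is made on squaryl chloride by addition–elimination. The ring A–ring B ether is made by SNAr on a fluorobenzaldehyde whose formyl group then becomes the ring B C6 oxygen (Baeyer–Villiger). The ring B–ring C ether is made by Ullmann coupling at an unhindered iodide; the bromide left at ring C C4 is then exchanged for iodide.
5. Order of rings: A, B, C and E are bought as arenes, D is formed in step 4, and fragments D–E and A–B–C are joined in step 12.

Key step: step 4

Remark (assumption): every hydroxyl is carried as a methyl ether except the ring D C3 oxygen, which arrives as an ethyl ether from the enol ether; all thirteen are released together at the end and the free polyphenol is handled under argon.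

**Route**

Step 1
Reactants: 1 squaric acid
Product: 2 squaryl dichloride (3,4-dichlorocyclobut-3-ene-1,2-dione)
Conditions: (COCl)2 (2.2 equiv), DMF (cat.), CH2Cl2, 0 °C to reflux
Reagents that add atoms: oxalyl chloride, ClC(=O)C(Cl)=O
Why: DMF-catalysed chlorination with oxalyl chloride (Vilsmeier-type activation) turns both vinylogous acid hydroxyls into chlorides, the standard entry to squaryl dichloride.

Step 2
Reactants: 2 squaryl dichloride; 3 3,4,5-trimethoxyphenol
Product: 5 3-methoxy-4-(3,4,5-trimethoxyphenoxy)cyclobut-3-ene-1,2-dione, via methyl ester chloride 4 (not isolated)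
Conditions: MeOH (1.0 equiv), CH2Cl2, 0 °C to rt, then purge with argon; 3, i-Pr2NEt, CH2Cl2, −40 °C to rt
Reagents that add atoms: methanol, CO
Why: Two successive addition–elimination substitutions at the vinylogous acid chloride carbons should give the mixed ester, because methanol replaces one chloride without base to give ester chloride 4, which is less electrophilic than 2, and the phenol then displaces the remaining chloride under amine base far faster than it could displace methoxide.

Step 3
Reactants: 5 3-methoxy-4-(3,4,5-trimethoxyphenoxy)cyclobut-3-ene-1,2-dione; 6 ethyl vinyl ether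
Product: 9 racemic 4-(1-ethoxyethenyl)-3,4-dimethoxy-2-(3,4,5-trimethoxyphenoxy)cyclobut-2-en-1-one, via 1-ethoxyvinyllithium 7 (not isolated), via lithium cyclobutenolate 8 (not isolated)
Conditions: 6, t-BuLi, THF, −78 to 0 °C; 5, THF, −78 °C; then MeOTf, −78 to 0 °C; Et3N, aq NaHCO3 quench
Reagents that add atoms: methyl trifluoromethanesulfonate, COS(=O)(=O)C(F)(F)F
Why: Carbonyl 1,2-addition of an α-alkoxyvinyllithium to a squarate ester followed by O-methylation of the lithium alkoxide is standard for dialkyl squarates, and here the carbonyl beside the methoxy-bearing carbon should react because the other carbonyl is conjugated with the stronger methoxy donor and is the less electrophilic of the two, which leaves the aryloxy group on the α-carbon of the remaining enone; the new quaternary carbon forms as a racemate and is erased in step 4.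

Step 4
Reactants: 9 racemic 4-(1-ethoxyethenyl)-3,4-dimethoxy-2-(3,4,5-trimethoxyphenoxy)cyclobut-2-en-1-one
Product: 12 5-ethoxy-3,4-dimethoxy-2-(3,4,5-trimethoxyphenoxy)phenol, via dienylketene 10 (not isolated), via cyclohexadienone 11 (not isolated)
Conditions: degassed toluene, 110 °C, argon
Reagents that add atoms: none
Why: Heating opens the cyclobutenone by conrotatory 4π electrocyclic cleavage of the C1–C4 bond to dienylketene 10, with the C4 methoxy group rotating outward and the ethoxyvinyl group inward, the usual torquoselectivity for a donor substituent, so that the vinyl group lies cis to the ketene. A thermal disrotatory 6π electrocyclisation then joins the ketene carbon (future ring D C1) to the vinyl CH2 (future C2) and closes ring D as cyclohexadienone 11, which tautomerises irreversibly to phenol 12. The closest known reaction is the Moore rearrangement of 4-alkenyl-4-alkoxycyclobutenones made from dialkyl squarates, which gives hydroquinone monoethers in the same way. No stereocentre is formed, and the racemic quaternary carbon of 9 becomes aromatic C4. The only selectivity needed is positional and it is fixed before the thermolysis: the four squarate carbons carry their oxygens unchanged into C1, C6, C5 and C4 and the enol ether supplies C3 and C2, so the aryloxy group ends on C6 beside the single free hydroxyl on C1. Closure to a five-membered lactone is excluded because the C4 oxygen is methylated.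

Step 5
Reactants: 13 2,4,6-trimethoxybenzaldehyde
Product: 15 2,4,6-trimethoxyphenol, via aryl formate 14 (not isolated)
Conditions: mCPBA, CH2Cl2, 0 °C to rt; aq NaHCO3 wash; then K2CO3 (cat.), MeOH, rt, argon
Reagents that add atoms: 3-chloroperoxybenzoic acid, OOC(=O)c1cccc(Cl)c1
Why: Baeyer–Villiger oxidation of an electron-rich benzaldehyde proceeds with aryl migration to the formate, which is cleaved by methanolysis to the phenol.

Step 6
Reactants: 16 1-fluoro-3,5-dimethoxybenzene
Product: 18 2-fluoro-4,6-dimethoxybenzaldehyde, via aryl iminium salt 17 (not isolated)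
Conditions: POCl3, DMF, 0 to 60 °C; then ice-water
Reagents that add atoms: N,N-dimethylformamide, CN(C)C=O; water, O
Why: Vilsmeier–Haack formylation is expected at the position para to one methoxy group and beside the small fluorine rather than at the more hindered position between the two methoxy groups, and any 4-fluoro-2,6-dimethoxy isomer would be removed by chromatography.

Step 7
Reactants: 15 2,4,6-trimethoxyphenol; 18 2-fluoro-4,6-dimethoxybenzaldehyde
Product: 19 2,4-dimethoxy-6-(2,4,6-trimethoxyphenoxy)benzaldehyde
Conditions: K2CO3, DMF, 120 °C, argon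
Reagents that add atoms: none
Why: Nucleophilic aromatic substitution (SNAr) of the fluoride ortho to the formyl group goes through a Meisenheimer intermediate stabilised by the aldehyde, and both methoxy groups sit meta to the reacting carbon so they do not oppose it.

Step 8
Reactants: 19 2,4-dimethoxy-6-(2,4,6-trimethoxyphenoxy)benzaldehyde
Product: 21 2,4-dimethoxy-6-(2,4,6-trimethoxyphenoxy)phenol, via aryl formate 20 (not isolated)
Conditions: mCPBA, CH2Cl2, 0 °C to rt; aq NaHCO3 wash; then K2CO3 (cat.), MeOH, rt, argon
Reagents that add atoms: 3-chloroperoxybenzoic acid, OOC(=O)c1cccc(Cl)c1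
Why: Baeyer–Villiger oxidation with migration of the aryl group, which carries ortho and para oxygen donors, turns the formyl carbon into the ring B C6 oxygen, and methanolysis of the formate frees the phenol.

Step 9
Reactants: 22 2-bromo-1,3-dimethoxybenzene
Product: 24 2-bromo-5-iodo-1,3-dimethoxybenzene, via aryl pinacol boronate 23 (not isolated)
Conditions: [Ir(OMe)(cod)]2 (cat.), 4,4'-di-tert-butyl-2,2'-bipyridine, B2pin2 (0.55 equiv), THF, 80 °C; then CuI (cat.), 1,10-phenanthroline, KI, MeOH/H2O, air, 80 °C
Reagents that add atoms: potassium iodide, [K+].[I-]; bis(pinacolato)diboron, CC1(C)OB(OC1(C)C)B1OC(C)(C)C(C)(C)O1 (its boron is held only in 23)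
Why: Sterically controlled iridium-catalysed C–H borylation takes the only C–H without an ortho substituent (para to bromine), and copper-mediated iododeboronation then replaces boron by iodine through transmetalation rather than electrophilic attack, so the C–Br bond and the activated C–H positions are left alone.

Step 10
Reactants: 21 2,4-dimethoxy-6-(2,4,6-trimethoxyphenoxy)phenol; 24 2-bromo-5-iodo-1,3-dimethoxybenzene
Product: 25 2-bromo-5-[2,4-dimethoxy-6-(2,4,6-trimethoxyphenoxy)phenoxy]-1,3-dimethoxybenzene
Conditions: CuI (10 mol %), picolinic acid (20 mol %), K3PO4, DMSO, 80 °C, argon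
Reagents that add atoms: none
Why: Ullmann-type copper-catalysed diaryl ether coupling with picolinic acid as ligand joins the hindered phenol to the unhindered C–I bond, while the C–Br bond is both intrinsically less reactive and flanked by two methoxy groups and should stay intact.

Step 11
Reactants: 25 2-bromo-5-[2,4-dimethoxy-6-(2,4,6-trimethoxyphenoxy)phenoxy]-1,3-dimethoxybenzene
Product: 27 5-[2,4-dimethoxy-6-(2,4,6-trimethoxyphenoxy)phenoxy]-2-iodo-1,3-dimethoxybenzene, via aryllithium 26 (not isolated)
Conditions: n-BuLi, THF, −78 °C; then I2, THF, −78 °C to rt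
Reagents that add atoms: iodine, II
Why: Bromine–lithium exchange gives a 2,6-dimethoxyaryllithium much faster than any ortho-lithiation at −78 °C, and quenching with iodine gives the aryl iodide at the same carbon.

Step 12
Reactants: 12 5-ethoxy-3,4-dimethoxy-2-(3,4,5-trimethoxyphenoxy)phenol; 27 5-[2,4-dimethoxy-6-(2,4,6-trimethoxyphenoxy)phenoxy]-2-iodo-1,3-dimethoxybenzene
Product: 28 1-{4-[2,4-dimethoxy-6-(2,4,6-trimethoxyphenoxy)phenoxy]-2,6-dimethoxyphenoxy}-5-ethoxy-3,4-dimethoxy-2-(3,4,5-trimethoxyphenoxy)benzene
Conditions: CuI (20 mol %), picolinic acid (40 mol %), K3PO4, DMSO, 100 °C, argon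
Reagents that add atoms: none
Why: Ullmann-type copper-catalysed etherification of an aryl iodide flanked by two methoxy groups with a phenol that has a single ortho substituent is the pairing that the picolinic acid system was designed for, and the classical copper-mediated version of this coupling is the usual way to join polymethoxylated phenols and 2,6-dimethoxyaryl halides.

Step 13
Reactants: 28 the fully alkylated pentaaryl tetraether
Product: 29 target tridecaphenol (rings A to E, CNP0243665.0)
Conditions: BBr3 (excess), CH2Cl2, −78 °C to rt, argon; then H2O, 0 °C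
Reagents that add atoms: none
Why: Lewis acid ether cleavage with BBr3 removes the twelve methyl groups and the ethyl group by bromide attack on the O-alkyl carbon of the boron-complexed ethers, whereas the four diaryl ether bonds have no sp3 carbon to attack and should survive.

**Compound list**

1 | squaric acid | OC1=C(O)C(=O)C1=O | starting material
2 | squaryl dichloride (3,4-dichlorocyclobut-3-ene-1,2-dione) | O=C1C(=O)C(Cl)=C1Cl | intermediate
3 | 3,4,5-trimethoxyphenol | COc1cc(O)cc(OC)c1OC | starting material
4 | 3-chloro-4-methoxycyclobut-3-ene-1,2-dione | O=C1C(=O)C(OC)=C1Cl | intermediate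
5 | 3-methoxy-4-(3,4,5-trimethoxyphenoxy)cyclobut-3-ene-1,2-dione | O=C1C(=O)C(OC)=C1Oc1cc(OC)c(OC)c(OC)c1 | intermediate
6 | ethyl vinyl ether | C=COCC | starting material
7 | 1-ethoxyvinyllithium | [Li]C(=C)OCC | intermediate
8 | lithium 1-(1-ethoxyethenyl)-2-methoxy-4-oxo-3-(3,4,5-trimethoxyphenoxy)cyclobut-2-en-1-olate (racemic) | [Li+].[O-]C1(C(=C)OCC)C(OC)=C(Oc2cc(OC)c(OC)c(OC)c2)C1=O | intermediate
9 | 4-(1-ethoxyethenyl)-3,4-dimethoxy-2-(3,4,5-trimethoxyphenoxy)cyclobut-2-en-1-one (racemic) | O=C1C(Oc2cc(OC)c(OC)c(OC)c2)=C(OC)C1(OC)C(=C)OCC | intermediate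
10 | (3Z)-5-ethoxy-3,4-dimethoxy-2-(3,4,5-trimethoxyphenoxy)hexa-1,3,5-trien-1-one | O=C=C(Oc1cc(OC)c(OC)c(OC)c1)/C(OC)=C(/OC)C(=C)OCC | intermediate
11 | 5-ethoxy-3,4-dimethoxy-2-(3,4,5-trimethoxyphenoxy)cyclohexa-2,4-dien-1-one | O=C1CC(OCC)=C(OC)C(OC)=C1Oc1cc(OC)c(OC)c(OC)c1 | intermediate
12 | 5-ethoxy-3,4-dimethoxy-2-(3,4,5-trimethoxyphenoxy)phenol (rings D–E) | Oc1cc(OCC)c(OC)c(OC)c1Oc1cc(OC)c(OC)c(OC)c1 | intermediate
13 | 2,4,6-trimethoxybenzaldehyde | O=Cc1c(OC)cc(OC)cc1OC | starting material
14 | 2,4,6-trimethoxyphenyl formate | O=COc1c(OC)cc(OC)cc1OC | intermediate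
15 | 2,4,6-trimethoxyphenol (ring A) | Oc1c(OC)cc(OC)cc1OC | intermediate
16 | 1-fluoro-3,5-dimethoxybenzene | COc1cc(F)cc(OC)c1 | starting material
17 | N-[(2-fluoro-4,6-dimethoxyphenyl)methylidene]-N-methylmethanaminium dichlorophosphate | C[N+](C)=Cc1c(F)cc(OC)cc1OC.[O-]P(=O)(Cl)Cl | intermediate
18 | 2-fluoro-4,6-dimethoxybenzaldehyde | O=Cc1c(F)cc(OC)cc1OC | intermediate
19 | 2,4-dimethoxy-6-(2,4,6-trimethoxyphenoxy)benzaldehyde | O=Cc1c(OC)cc(OC)cc1Oc1c(OC)cc(OC)cc1OC | intermediate
20 | 2,4-dimethoxy-6-(2,4,6-trimethoxyphenoxy)phenyl formate | O=COc1c(OC)cc(OC)cc1Oc1c(OC)cc(OC)cc1OC | intermediate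
21 | 2,4-dimethoxy-6-(2,4,6-trimethoxyphenoxy)phenol (rings A–B) | Oc1c(OC)cc(OC)cc1Oc1c(OC)cc(OC)cc1OC | intermediate
22 | 2-bromo-1,3-dimethoxybenzene | COc1cccc(OC)c1Br | starting material
23 | 2-(4-bromo-3,5-dimethoxyphenyl)-4,4,5,5-tetramethyl-1,3,2-dioxaborolane | COc1cc(B2OC(C)(C)C(C)(C)O2)cc(OC)c1Br | intermediate
24 | 2-bromo-5-iodo-1,3-dimethoxybenzene | COc1cc(I)cc(OC)c1Br | intermediate
25 | 2-bromo-5-[2,4-dimethoxy-6-(2,4,6-trimethoxyphenoxy)phenoxy]-1,3-dimethoxybenzene | COc1cc(Oc2c(OC)cc(OC)cc2Oc2c(OC)cc(OC)cc2OC)cc(OC)c1Br | intermediate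
26 | {4-[2,4-dimethoxy-6-(2,4,6-trimethoxyphenoxy)phenoxy]-2,6-dimethoxyphenyl}lithium | [Li]c1c(OC)cc(Oc2c(OC)cc(OC)cc2Oc2c(OC)cc(OC)cc2OC)cc1OC | intermediate
27 | 5-[2,4-dimethoxy-6-(2,4,6-trimethoxyphenoxy)phenoxy]-2-iodo-1,3-dimethoxybenzene (rings A–B–C) | COc1cc(Oc2c(OC)cc(OC)cc2Oc2c(OC)cc(OC)cc2OC)cc(OC)c1I | intermediate
28 | 1-{4-[2,4-dimethoxy-6-(2,4,6-trimethoxyphenoxy)phenoxy]-2,6-dimethoxyphenoxy}-5-ethoxy-3,4-dimethoxy-2-(3,4,5-trimethoxyphenoxy)benzene | CCOc1cc(Oc2c(OC)cc(Oc3c(OC)cc(OC)cc3Oc3c(OC)cc(OC)cc3OC)cc2OC)c(Oc2cc(OC)c(OC)c(OC)c2)c(OC)c1OC | intermediate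
29 | target tridecaphenol, CNP0243665.0 (no stereocentres) | Oc1cc(O)c(Oc2cc(O)cc(O)c2Oc2cc(O)c(Oc3cc(O)c(O)c(O)c3Oc3cc(O)c(O)c(O)c3)c(O)c2)c(O)c1 | target

**Step count**

Total: 13 steps. Longest linear sequence: 7 steps (5 or 6, then 7, 8, 10, 11, 12, 13). The ring D–E branch is 6 steps (1, 2, 3, 4, 12, 13).

**Steps most likely to fail**

Step 3. The vinyllithium may attack the carbonyl beside the aryloxy carbon as well, which would scramble the position of the aryloxy group on ring D. The fallback removes the regiochemical choice and sets out from 2. Two equivalents of 3 with i-Pr2NEt in CH2Cl2 should give the symmetrical 3,4-bis(3,4,5-trimethoxyphenoxy)cyclobut-3-ene-1,2-dione F1. Addition of 7 at −78 °C can then give only one alkoxide, lithium 1-(1-ethoxyethenyl)-4-oxo-2,3-bis(3,4,5-trimethoxyphenoxy)cyclobut-2-en-1-olate F2, which is methylated with MeOTf to 4-(1-ethoxyethenyl)-4-methoxy-2,3-bis(3,4,5-trimethoxyphenoxy)cyclobut-2-en-1-one F3. One equivalent of NaOMe in MeOH/THF at 0 °C then exchanges, by conjugate addition–elimination, only the aryloxy group on the β-carbon of the enone (the vinylogous ester position); the α-aryloxy group cannot leave this way. The fallback comes back to the route at 9.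

Step 12. Oxidative addition at the iodide flanked by two methoxy groups may be too slow when both partners are large and used near 1:1, so that protodeiodination of 27 competes. The fallback changes the order of bond formation and sets out from 12. Phenol 12 is coupled with a large excess of commercial 2-iodo-1,3-dimethoxybenzene (stoichiometric CuI, Cs2CO3, 2,2,6,6-tetramethylheptane-3,5-dione, NMP, 120 °C) to give 1-(2,6-dimethoxyphenoxy)-5-ethoxy-3,4-dimethoxy-2-(3,4,5-trimethoxyphenoxy)benzene F4. Iridium-catalysed C–H borylation (as in step 9) should take the only C–H without an ortho substituent, the one para to the new ether oxygen on ring C, giving pinacol boronate F5 (2-{4-[5-ethoxy-3,4-dimethoxy-2-(3,4,5-trimethoxyphenoxy)phenoxy]-3,5-dimethoxyphenyl}-4,4,5,5-tetramethyl-1,3,2-dioxaborolane). Copper-mediated iododeboronation in the same flask gives 1-(4-iodo-2,6-dimethoxyphenoxy)-5-ethoxy-3,4-dimethoxy-2-(3,4,5-trimethoxyphenoxy)benzene F6. Its unhindered iodide is coupled with hindered phenol 21 under the conditions of step 10, and the fallback comes back to the route at 28.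

Step 13. Cleavage of thirteen ethers may stop short, and the pyrogallol-type rings D and E may oxidise in air during work-up and chromatography of the free polyphenol. The fallback sets out from 28. After the BBr3 treatment the crude product is not purified but acetylated at once (Ac2O, pyridine, DMAP) to the tridecaacetate of the target F7, which is stable and can be separated on silica from partly alkylated material. Acid methanolysis (HCl generated from AcCl in MeOH, argon, 0 °C to rt) then releases the phenols without passing through phenoxides, and the fallback comes back to the route at 29.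

**Further compounds**

F1 | step 3 | 3,4-bis(3,4,5-trimethoxyphenoxy)cyclobut-3-ene-1,2-dione | O=C1C(=O)C(Oc2cc(OC)c(OC)c(OC)c2)=C1Oc1cc(OC)c(OC)c(OC)c1
F2 | step 3 | lithium 1-(1-ethoxyethenyl)-4-oxo-2,3-bis(3,4,5-trimethoxyphenoxy)cyclobut-2-en-1-olate (racemic) | [Li+].[O-]C1(C(=C)OCC)C(Oc2cc(OC)c(OC)c(OC)c2)=C(Oc2cc(OC)c(OC)c(OC)c2)C1=O
F3 | step 3 | 4-(1-ethoxyethenyl)-4-methoxy-2,3-bis(3,4,5-trimethoxyphenoxy)cyclobut-2-en-1-one (racemic) | O=C1C(Oc2cc(OC)c(OC)c(OC)c2)=C(Oc2cc(OC)c(OC)c(OC)c2)C1(OC)C(=C)OCC
F4 | step 12 | 1-(2,6-dimethoxyphenoxy)-5-ethoxy-3,4-dimethoxy-2-(3,4,5-trimethoxyphenoxy)benzene | CCOc1cc(Oc2c(OC)cccc2OC)c(Oc2cc(OC)c(OC)c(OC)c2)c(OC)c1OC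
F5 | step 12 | 2-{4-[5-ethoxy-3,4-dimethoxy-2-(3,4,5-trimethoxyphenoxy)phenoxy]-3,5-dimethoxyphenyl}-4,4,5,5-tetramethyl-1,3,2-dioxaborolane | CCOc1cc(Oc2c(OC)cc(B3OC(C)(C)C(C)(C)O3)cc2OC)c(Oc2cc(OC)c(OC)c(OC)c2)c(OC)c1OC
F6 | step 12 | 1-(4-iodo-2,6-dimethoxyphenoxy)-5-ethoxy-3,4-dimethoxy-2-(3,4,5-trimethoxyphenoxy)benzene | CCOc1cc(Oc2c(OC)cc(I)cc2OC)c(Oc2cc(OC)c(OC)c(OC)c2)c(OC)c1OC
F7 | step 13 | tridecaacetate of the target | CC(=O)Oc1cc(OC(C)=O)c(Oc2cc(OC(C)=O)cc(OC(C)=O)c2Oc2cc(OC(C)=O)c(Oc3cc(OC(C)=O)c(OC(C)=O)c(OC(C)=O)c3Oc3cc(OC(C)=O)c(OC(C)=O)c(OC(C)=O)c3)c(OC(C)=O)c2)c(OC(C)=O)c1
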